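The earlier runs and the new flask were generated by integration with constants of no real substance; the scatter is artificial.

We read these flasks at 20 h, and what differs between them is the charge of solid substrate.

| setting | ash | cedar | eta | delta | beta | gamma |
|---|---|---|---|---|---|---|
| solid substrate | 0.20 M | 1.2 M | 0.15 M | 0.30 M | 0.60 M | 1.0 M |
| remark | run made earlier | run made earlier |  |  |  |  |
| time |  |  | 20 h | 20 h | 20 h | 20 h |

| run | time / h | product / % | solid substrate / % |
|---|---|---|---|
| ash | 1.33 | 0.1 | 94.6 |
| ash | 4.00 | 2.5 | 84.8 |
| ash | 6.00 | 4.7 | 78.6 |
| ash | 10.0 | 10.5 | 66.5 |
| cedar | 0.833 | 0 | 100.1 |
| cedar | 2.00 | 0.7 | 98.3 |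
| cedar | 4.00 | 0.4 | 97.4 |
| cedar | 10.0 | 1.9 | 94.5 |

(scatter of a reading: 0.3 percentage points)

- given per volume of solution although it is solid: solid substrate
- the numbers in the tables scatter by 0.3 percentage points (one standard deviation)
- steps thought possible: starting material <-> product; solid substrate <-> starting material
- at the start none of the solid substrate is in solution
- what has only dissolved of solid substrate counts as not reacted

* all flasks from highest to lowest amount of product, in percent of the solid substrate charged, at 20 h (eta / delta / beta / gamma)
* the amount of product, in percent of the solid substrate charged of the flask you put first, at 20 h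
* the amount of product, in percent of the solid substrate charged of the flask you put last, at 20 h

At 10.0 h the ash run has lost 0.0670 M of solid and the cedar run 0.0660 M, and their product stands at 0.0210 M and 0.0228 M, though cedar was charged 6.00 times as heavily. Our bench rule for a flask that still holds solid, at a given time, is therefore to count in molar, taking the amount made as independent of the charge (zero order in solid), and to divide by the charge for the percentage.

Over the last ash interval product rose by 0.00290 M h⁻¹, and this molar slope, product gained per hour in molar, is what we carry. Run straight on, it gives 0.0500 M at 20 h, so 33.3% in eta and 5.00% in gamma.

Going round once more, we test that answer against the solid. The same straight line for solid lost gives 0.127 M, a ratio of 0.850 to eta's charge. The rule stops where this ratio reaches one, and by this line eta stays inside.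

The forecast gives eta > delta > beta > gamma, with 41% and 6.2%, holding that “excess solid does not affect the rate”. Its top stands above ours.

The simulation gives eta > delta > beta > gamma, with 29.3% and 4.39%, which is 0.0439 M of product in eta and 0.0439 M in gamma. Eta holds 49.4% starting material beside that product, and from 10.0 h to 20.0 h it added 0.0236 M where our slope adds 0.0290 M. In gamma solid still stood at 88.2% at 20.0 h, and the dissolving was still running then, starting material being made 2.13 times as fast as it was used up, each step taken net. By the step between them alone, starting material and product in gamma relax with a half-life of 2.31 h, short against the 20 h.

    starting material ⇌ product (K = 0.760, k = 3.60 × 10⁻⁵ s⁻¹)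
    solid substrate ⇌ starting material, rate k2*(cs2 - [starting material]) while solid is left; crystals form when [starting material] > cs2 (solubility = 0.170 M, k = 1.30 × 10⁻⁵ s⁻¹)

For gamma left until 2.0 d, the slope carried on from its 0.0439 M gives 12.5%. The computed flask gives 8.66%, lower than the line.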